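Count the Dx. Each Ty takes two Dx on one Dz and each mono adduct takes one, so I hold two amounts against each other: the Dx charged and twice the Dz charged.

| flask | Dz | Dx | remark | time |
|---|---|---|---|---|
| eta | 0.090 M | 0.216 M (in portions, 4) | run made earlier; portions every 40 min |  |
| gamma | 0.14 M | 0.216 M (in portions, 4) | run made earlier; portions every 40 min |  |
| flask | 0.18 M | 0.216 M (in portions, 4) | the portions of Dx follow each other after 40 min, the first at the start | 15 d |

| run | time / d | Dz / % | Dw / % | Ty / % |
|---|---|---|---|---|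
| eta | 1.25 | 15 | 7 | 60 |
| eta | 2.00 | 9 | 7 | 72 |
| eta | 3.00 | 3 | 5 | 85 |
| eta | 5.00 | 0 | 3 | 88 |
| eta | 8.00 | 2 | 1 | 96 |
| eta | 12.0 | 0 | 1 | 100 |
| eta | 20.0 | 0 | 0 | 100 |
| gamma | 1.25 | 19 | 9 | 48 |
| gamma | 2.00 | 15 | 7 | 56 |
| gamma | 3.00 | 11 | 8 | 64 |
| gamma | 5.00 | 12 | 7 | 67 |
| gamma | 8.00 | 11 | 6 | 67 |
| gamma | 12.0 | 8 | 7 | 70 |
| gamma | 20.0 | 9 | 7 | 69 |

(scatter of a reading: 1.5 percentage points)

- steps thought possible: Dz + Dx -> Dw; Dz + Dx -> Qe; Dx + Dw -> Ty; Dx + Qe -> Ty; Dz -> Ja; Dw <-> Eb; Dz <-> Ju
- what has gone from Dz into another species counts as reacted, even if it can come back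
- the reaction counts as stopped when no species that holds the Dz changes by six tenths of a point or more over the second half of the time

- which holds at 15 d: what has brought the reaction to rest, or that it has not come to rest (all of Dz has reacted / it is still moving / Dx has run out first)
- conversion of Dz at 15 d
- amount of Dw at 15 d, in percent of the Dz charged
- amount of Ty at 15 d, in percent of the Dz charged
- amount of Eb at 15 d, in percent of the Dz charged
- amount of Dw if the flask were left three thousand times as long, in percent of the Dz charged

For the new flask, Dx charged over twice the Dz charged is 0.600. I call this ratio the cover. Below one it marks Dx as the limiting reagent and is the ceiling on Ty, as a fraction of the Dz charged. The eta run has a cover of 1.20 and reads Ty 100% at 12.0 d. The gamma run has a cover of 0.771, and its Ty stays between 67% and 70% from 5.00 d to 20.0 d, with Dz reading 9% at the end. Time adds little there. In the gamma run the gap, cover minus last Ty, reads 0.0814, which I take as Dx held in mono adducts, on the cover's scale of twice the Dz charged. The new flask's cover is lower than gamma's and below one, so I name Dx as limiting, and gamma's gap puts Ty near 51.9%.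

The forecast answers: Dx has run out first, with conversion 82%, Dw 11%, Ty 48%, Eb 10%, and Dw 11% after the long wait: “With Dx gone, Dw stays at its equilibrium share, even over very long times.” Its Ty lies below mine.

The flask answers: Dx has run out first, with Dx 0% at 15.0 d, conversion 81.4%, Dw 9.14%, Ty 48.4%, Eb 11.0%, and Dw 9.14% after the long wait.

    Dz + Dx → Dw (k = 0.357 L mol⁻¹ h⁻¹)
    Dz + Dx → Qe (k = 0.241 L mol⁻¹ h⁻¹)
    Dx + Dw → Ty (k = 0.870 L mol⁻¹ h⁻¹)
    Dx + Qe → Ty (k = 1.81 L mol⁻¹ h⁻¹)
    Dz → Ja (k = 2.40 × 10⁻⁵ h⁻¹)
    Dw ⇌ Eb (K = 1.20, k = 0.289 h⁻¹)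
    Dz ⇌ Ju (K = 0.520, k = 0.0801 h⁻¹)

The flask's Ty stands 0.116 under its cover, a wider gap than the one read in gamma, and my Ty stands higher than the flask's. A neighbour flask has 1.72 times the Dz of this flask and the same Dx. Its cover is 0.348, and carrying this flask's gap over puts its Ty at 23.2%. That neighbour ends with Dx at 0% and Ty at 22.5%.

Readings and results come from a simulation with made-up constants, noise included.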